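Ring C is disconnected at C13=C15: a ring-closing metathesis joins a vinyl group on the C11 ketal carbon to a 1-ethoxyvinyl group on the C17 carbinol carbon. The step exploits the adjacent C15 ketone and C13 carbinol of ring C: the ethoxy group marks C15, so one oxidation of the ring enol ether gives the acyloin without regiochemical choice. The precursor carries rings A, B and D, every stereocentre except C13, the C11 methyl ketal and a silylated C17 carbinol. The ethoxyvinyl group is added only after the acid ketalisation, to a C17 ketone kept distinct from C21, whose silyl ether also steers the addition.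

Key step: step 21

Remark: Cn is the nth atom of the target SMILES; rings are A (pyranone), B (dihydropyran), C (cycloheptane) and D (cyclopentenone).
Remark: an enol ether survives neither acidic methanol nor the free pyranone hydroxyl, and a vinyl Grignard reagent cannot be used beside ring D ketones; steps 14–17 are ordered accordingly, and C17 and C21 are carried as differently protected carbinols.
Remark: step 9 is written for the expected cis-alcohol; its C17 epimer would be carried along and converges in step 15.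
Remark: the target is taken to exist as the closed C11 hemiketal drawn (axial hydroxyl, trans B/C fusion).

Step 1
Reactants: 1 3-methylpentane-2,4-dione; 2 carbon dioxide
Product: 3 4-methyl-3,5-dioxohexanoic acid
Conditions: LiN(i-Pr)2 (2.2 equiv), THF, −78 → 0 °C; CO2, −78 °C; aq. HCl
Reagents that add atoms: none
Why: Double deprotonation gives the β-diketone dianion, which is carboxylated at its terminal and more basic carbon (dianion carboxylation).

Step 2
Reactants: 3 4-methyl-3,5-dioxohexanoic acid
Product: 4 4-hydroxy-5,6-dimethyl-2H-pyran-2-one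
Conditions: 1,1'-carbonyldiimidazole, THF, rt; aq. HCl
Reagents that add atoms: none
Why: The acyl imidazole is captured by the enol oxygen of the C5 ketone and the lactone tautomerises to the aromatic 4-hydroxy-2-pyranone (cyclodehydration of a 3,5-dioxo acid).

Step 3
Reactants: 4 4-hydroxy-5,6-dimethyl-2H-pyran-2-one; 5 formaldehyde
Product: 6 4-hydroxy-5,6-dimethyl-3-[(phenylsulfonyl)methyl]-2H-pyran-2-one
Conditions: PhSO2H, aq. CH2O, EtOH/H2O, rt
Reagents that add atoms: benzenesulfinic acid, O=S(O)c1ccccc1
Why: Knoevenagel condensation at the nucleophilic C3 gives the 3-methylidene dione, which the sulfinate traps at sulfur (three-component sulfonylmethylation), so that the reactive methide is stored as a stable sulfone.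

Step 4
Reactants: 7 (S)-5,5-dimethyl-4-phenyloxazolidin-2-one; 8 (E)-but-2-enoyl chloride
Product: 9 (S)-3-[(E)-but-2-enoyl]-5,5-dimethyl-4-phenyloxazolidin-2-one
Conditions: n-BuLi, THF, −78 °C; then 8, −78 → 0 °C
Reagents that add atoms: none
Why: N-Acylation of the lithiated oxazolidinone by the acid chloride gives the enoyl imide without touching the (E)-alkene.

Step 5
Reactants: 10 2,2-dimethylcyclopentane-1,3-dione
Product: 11 (S)-3-hydroxy-2,2-dimethylcyclopentan-1-one
Conditions: (R)-2-methyl-CBS-oxazaborolidine (10 mol%), BH3·SMe2 (0.6 equiv), THF, −20 °C; MeOH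
Reagents that add atoms: none
Why: Corey–Bakshi–Shibata reduction of one of the two equivalent ketones, in which the (R)-catalyst should deliver hydride with the quaternary carbon in the place of the large group so that the (S)-carbinol (C21) results, the hydroxy ketone being reduced more slowly than the dione.

Step 6
Reactants: 11 (S)-3-hydroxy-2,2-dimethylcyclopentan-1-one
Product: 12 (S)-3-(tert-butyldimethylsilyloxy)-2,2-dimethylcyclopentan-1-one
Conditions: t-BuMe2SiOTf, 2,6-lutidine, CH2Cl2, 0 °C
Reagents that add atoms: tert-butyldimethylsilyl triflate, CC(C)(C)[Si](C)(C)OS(=O)(=O)C(F)(F)F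
Why: Silylation of the hindered secondary alcohol with the silyl triflate gives an ether that survives all steps up to step 18 and later shields one face of ring D.

Step 7
Reactants: 12 (S)-3-(tert-butyldimethylsilyloxy)-2,2-dimethylcyclopentan-1-one
Product: 14 (S)-4-(tert-butyldimethylsilyloxy)-5,5-dimethylcyclopent-2-en-1-one, via silyl enol ether 13 (not isolated)
Conditions: LiN(i-Pr)2, Me3SiCl, THF, −78 °C; then Pd(OAc)2 (1.1 equiv), MeCN, rt
Reagents that add atoms: none
Why: The ketone can enolise only toward its CH2 group, and Saegusa–Ito oxidation of the silyl enol ether (palladium enolate, β-hydride elimination) gives the enone.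

Step 8
Reactants: 14 (S)-4-(tert-butyldimethylsilyloxy)-5,5-dimethylcyclopent-2-en-1-one
Product: 15 (S)-4-(tert-butyldimethylsilyloxy)-2-iodo-5,5-dimethylcyclopent-2-en-1-one
Conditions: I2, pyridine, CH2Cl2, 0 °C → rt
Reagents that add atoms: iodine, II
Why: Conjugate addition of pyridine, iodination of the enolate and elimination place iodine on the α-carbon C19 (α-iodination of a cyclic enone).

Step 9
Reactants: 15 (S)-4-(tert-butyldimethylsilyloxy)-2-iodo-5,5-dimethylcyclopent-2-en-1-one
Product: 16 (1S,4S)-4-(tert-butyldimethylsilyloxy)-2-iodo-5,5-dimethylcyclopent-2-en-1-ol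
Conditions: NaBH4, CeCl3·7H2O, MeOH, −78 °C
Reagents that add atoms: none
Why: Luche 1,2-reduction, in which hydride should add anti to the silyloxy group to give the cis-alcohol; this carbinol centre (C17) is temporary and is oxidised again in step 15.

Step 10
Reactants: 16 (1S,4S)-4-(tert-butyldimethylsilyloxy)-2-iodo-5,5-dimethylcyclopent-2-en-1-ol
Product: 17 triethylsilyl ether of 16
Conditions: Et3SiCl, imidazole, DMF, 0 °C → rt
Reagents that add atoms: chlorotriethylsilane, CC[Si](CC)(CC)Cl
Why: Silylation masks the hydroxyl for the organometallic step, and the triethylsilyl ether can later be cleaved by mild acid beside the tert-butyldimethylsilyl ether.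

Step 11
Reactants: 17 triethylsilyl ether of 16; 9 (S)-3-[(E)-but-2-enoyl]-5,5-dimethyl-4-phenyloxazolidin-2-one
Product: 20 3-alkenylbutanoyl imide, via alkenyllithium 18 (not isolated), via alkenylmagnesium bromide 19 (not isolated)
Conditions: t-BuLi (2.0 equiv), Et2O, −78 °C; MgBr2·OEt2; CuBr·SMe2 (0.3 equiv), 9, THF, −78 → −20 °C; aq. NH4Cl
Reagents that add atoms: none
Why: Iodine–lithium exchange and transmetalation give the alkenyl Grignard reagent, whose copper-catalysed 1,4-addition to the magnesium-chelated s-cis enoyl imide occurs on the face opposite to the phenyl group and so sets C26 (R) under auxiliary control.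

Step 12
Reactants: 20 3-alkenylbutanoyl imide
Product: 22 (R)-3-alkenylbutanal, via hemiaminal 21 (not isolated)
Conditions: i-Bu2AlH, CH2Cl2, −78 °C; aq. potassium sodium tartrate, rt
Reagents that add atoms: none
Why: The 5,5-dimethyl groups block attack at the ring carbonyl, so hydride adds only to the exocyclic carbonyl and the stable hemiaminal releases the aldehyde and the auxiliary on work-up (reduction of an N-acyl oxazolidinone to the aldehyde).

Step 13
Reactants: 22 (R)-3-alkenylbutanal; 6 4-hydroxy-5,6-dimethyl-3-[(phenylsulfonyl)methyl]-2H-pyran-2-one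
Product: 24 ring A/B lactol, via methylidene pyrandione 23 (not isolated)
Conditions: (R)-α,α-diphenylprolinol trimethylsilyl ether (20 mol%), NaHCO3, CH2Cl2, 0 °C → rt
Reagents that add atoms: none
Why: The base frees the methide from the sulfone, and the (E)-enamine of 22 adds through C28 to its CH2 terminus on the face not covered by the diphenyl(silyloxy)methyl group of the (R)-catalyst, which sets C28 (R) under catalyst control, before hydrolysis and hemiacetalisation close ring B (enamine-catalysed Michael addition–hemiacetalisation, the equivalent of an inverse-demand oxa-Diels–Alder reaction).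

Step 14
Reactants: 24 ring A/B lactol; 25 vinylmagnesium bromide
Product: 27 C11 allylic alcohol with free C17 hydroxyl, via triethylsilyl ether 26 (not isolated)
Conditions: CH2=CHMgBr (4 equiv), THF, −78 → 0 °C; aq. NH4Cl; then AcOH/THF/H2O (3:1:1), rt
Reagents that add atoms: none
Why: The Grignard reagent deprotonates the lactol, which opens to the aldehyde and the magnesium pyranonate (a form in which the pyranone is protected), 1,2-addition then gives the allylic alcohol as an inconsequential epimer mixture, and aqueous acetic acid removes only the triethylsilyl group.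

Step 15
Reactants: 27 C11 allylic alcohol with free C17 hydroxyl
Product: 28 C11 vinyl ketone/C17 enone
Conditions: MnO2 (excess), CH2Cl2, rt
Reagents that add atoms: none
Why: Both secondary alcohols are allylic and are oxidised by MnO2 under neutral conditions while the silyl ether at C21 stays, and the C11 vinyl ketone is buffered as its cyclic hemiketal to the pyranone hydroxyl.

Step 16
Reactants: 28 C11 vinyl ketone/C17 enone
Product: 29 C11 methyl vinyl ketal (ring B closed)
Conditions: pyridinium p-toluenesulfonate (10 mol%), MeOH, 3 Å molecular sieves, rt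
Reagents that add atoms: methanol, CO
Why: Acid-catalysed exchange of the hemiketal hydroxyl for methoxy is reversible and should end at the ketal with axial methoxy (anomeric effect) and equatorial vinyl group trans to the equatorial C28 side chain, which sets C11; no enol ether is present yet, so the acid does no harm.

Step 17
Reactants: 29 C11 methyl vinyl ketal (ring B closed); 30 ethyl vinyl ether
Product: 33 C17 ethoxyvinyl carbinol, via 1-ethoxyvinyllithium 31 (not isolated), via dichloro(1-ethoxyvinyl)cerium 32 (not isolated)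
Conditions: 30, t-BuLi, THF, −78 → 0 °C; CeCl3, −78 °C; then 29, −78 °C; aq. NaHCO3
Reagents that add atoms: none
Why: C17 is the only ketone and cannot enolise, the organocerium reagent adds 1,2 and is too weakly basic and too selective to attack the pyranone, and it should approach anti to the bulky silyloxy group at C21, which sets C17 (R) (nucleophilic addition of an acyl anion equivalent).

Step 18
Reactants: 33 C17 ethoxyvinyl carbinol
Product: 34 C17,C21-diol
Conditions: Bu4NF, THF, 0 °C → rt
Reagents that add atoms: none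
Why: Fluoride cleaves the secondary silyl ether under basic conditions that leave the enol ether and the ketal untouched (desilylation).

Step 19
Reactants: 34 C17,C21-diol
Product: 35 ring D hydroxy enone
Conditions: MnO2 (excess), CH2Cl2, rt
Reagents that add atoms: none
Why: The C21 alcohol is allylic and is oxidised by MnO2 under neutral conditions to the ring D enone, whereas the tertiary C17 alcohol cannot be oxidised (allylic oxidation).

Step 20
Reactants: 35 ring D hydroxy enone
Product: 36 metathesis precursor (C11 vinyl ketal, C17 trimethylsilyloxy ethoxyvinyl)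
Conditions: 1-(trimethylsilyl)imidazole, CH2Cl2, 40 °C
Reagents that add atoms: 1-(trimethylsilyl)imidazole, C[Si](C)(C)n1ccnc1
Why: The neutral silyl donor caps the hindered tertiary alcohol without acid (silylation), so that the enol ether survives and the hydroxyl can no longer exchange into the C11 ketal.

Step 21
Reactants: 36 metathesis precursor (C11 vinyl ketal, C17 trimethylsilyloxy ethoxyvinyl)
Product: 37 tetracyclic C15 ethyl enol ether
Conditions: second-generation Grubbs catalyst (10 mol%), toluene (0.002 M), 80 °C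
Reagents that add atoms: none
Why: The ruthenium benzylidene should exchange onto the only monosubstituted alkene, the C11 vinyl group, and the new alkylidene adds across the 1,1-disubstituted enol ether in a [2+2] cycloaddition, the ruthenacyclobutane opening to the C13=C15 bond with loss of ethene, which escapes and makes the closure irreversible. The closest known reaction type is ring-closing metathesis of a terminal olefin with a 1-alkoxyvinyl group to a cyclic enol ether with ruthenium N-heterocyclic-carbene catalysts. Ring C closes as a cycloheptene whose other five atoms are already held by ring B (C11–C28) and ring D (C17–C19); the vinyl group and the C28 side chain are trans-diequatorial on ring B, so the trans B/C fusion of the target follows. No stereocentre is formed. The step needs initiation at the vinyl group and not at the enol ether, where an unreactive ruthenium alkoxycarbene would form; the shielding of the enol ether by the quaternary C17 and its silyloxy group, the trisubstituted electron-poor character of the ring D and pyranone double bonds, and high dilution against cross-metathesis should secure this.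

Step 22
Reactants: 37 tetracyclic C15 ethyl enol ether
Product: 40 target CNP0525404.1, via ethoxy epoxide 38 (not isolated), via ketol silyl ether 39 (not isolated)
Conditions: dimethyldioxirane, acetone/CH2Cl2, −78 → 0 °C; then 0.5 M aq. HCl, THF, 0 °C → rt
Reagents that add atoms: dimethyldioxirane, CC1(C)OO1; water, O
Why: Dimethyldioxirane epoxidises only the electron-rich C13=C15 enol ether, on the face anti to the axial C11 methoxy and C17 silyloxy groups, which sets C13 (R), and dilute aqueous acid then opens the alkoxy epoxide to the C15 ketone and C13 carbinol, removes the silyl group and exchanges methoxy for hydroxyl at C11 to give the anomerically favoured hemiketal (Rubottom-type oxidation followed by hydrolysis).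

Compound list
1 | 3-methylpentane-2,4-dione | CC(=O)C(C)C(C)=O | starting material
2 | carbon dioxide | O=C=O | starting material
3 | 4-methyl-3,5-dioxohexanoic acid | CC(=O)C(C)C(=O)CC(=O)O | intermediate
4 | 4-hydroxy-5,6-dimethyl-2H-pyran-2-one | Cc1oc(=O)cc(O)c1C | intermediate
5 | formaldehyde | C=O | starting material
6 | 4-hydroxy-5,6-dimethyl-3-[(phenylsulfonyl)methyl]-2H-pyran-2-one | Cc1oc(=O)c(CS(=O)(=O)c2ccccc2)c(O)c1C | intermediate
7 | (S)-5,5-dimethyl-4-phenyloxazolidin-2-one | O=C1N[C@@H](c2ccccc2)C(C)(C)O1 | starting material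
8 | (E)-but-2-enoyl chloride | C/C=C/C(Cl)=O | starting material
9 | (S)-3-[(E)-but-2-enoyl]-5,5-dimethyl-4-phenyloxazolidin-2-one | C/C=C/C(=O)N1[C@@H](c2ccccc2)C(C)(C)OC1=O | intermediate
10 | 2,2-dimethylcyclopentane-1,3-dione | CC1(C)C(=O)CCC1=O | starting material
11 | (S)-3-hydroxy-2,2-dimethylcyclopentan-1-one | O=C1CC[C@H](O)C1(C)C | intermediate
12 | (S)-3-(tert-butyldimethylsilyloxy)-2,2-dimethylcyclopentan-1-one | O=C1CC[C@H](O[Si](C)(C)C(C)(C)C)C1(C)C | intermediate
13 | (S)-4-(tert-butyldimethylsilyloxy)-5,5-dimethyl-1-(trimethylsilyloxy)cyclopent-1-ene | C[Si](C)(C)OC1=CC[C@H](O[Si](C)(C)C(C)(C)C)C1(C)C | intermediate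
14 | (S)-4-(tert-butyldimethylsilyloxy)-5,5-dimethylcyclopent-2-en-1-one | O=C1C=C[C@H](O[Si](C)(C)C(C)(C)C)C1(C)C | intermediate
15 | (S)-4-(tert-butyldimethylsilyloxy)-2-iodo-5,5-dimethylcyclopent-2-en-1-one | O=C1C(I)=C[C@H](O[Si](C)(C)C(C)(C)C)C1(C)C | intermediate
16 | (1S,4S)-4-(tert-butyldimethylsilyloxy)-2-iodo-5,5-dimethylcyclopent-2-en-1-ol (hydroxyl and silyloxy cis) | O[C@@H]1C(I)=C[C@H](O[Si](C)(C)C(C)(C)C)C1(C)C | intermediate
17 | (1S,4S)-4-(tert-butyldimethylsilyloxy)-2-iodo-5,5-dimethyl-1-(triethylsilyloxy)cyclopent-2-ene | CC[Si](CC)(CC)O[C@@H]1C(I)=C[C@H](O[Si](C)(C)C(C)(C)C)C1(C)C | intermediate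
18 | alkenyllithium from 17 (lithium in place of iodine) | [Li]C1=C[C@H](O[Si](C)(C)C(C)(C)C)C(C)(C)[C@@H]1O[Si](CC)(CC)CC | intermediate
19 | alkenylmagnesium bromide from 18 | Br[Mg]C1=C[C@H](O[Si](C)(C)C(C)(C)C)C(C)(C)[C@@H]1O[Si](CC)(CC)CC | intermediate
20 | (S)-3-{(R)-3-[(3S,5R)-3-(tert-butyldimethylsilyloxy)-4,4-dimethyl-5-(triethylsilyloxy)cyclopent-1-en-1-yl]butanoyl}-5,5-dimethyl-4-phenyloxazolidin-2-one | O=C(C[C@@H](C)C1=C[C@H](O[Si](C)(C)C(C)(C)C)C(C)(C)[C@@H]1O[Si](CC)(CC)CC)N2[C@@H](c3ccccc3)C(C)(C)OC2=O | intermediate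
21 | hemiaminal of 20 (exocyclic carbonyl reduced to CH–OH, carbinol epimers) | OC(C[C@@H](C)C1=C[C@H](O[Si](C)(C)C(C)(C)C)C(C)(C)[C@@H]1O[Si](CC)(CC)CC)N2[C@@H](c3ccccc3)C(C)(C)OC2=O | intermediate
22 | (R)-3-[(3S,5R)-3-(tert-butyldimethylsilyloxy)-4,4-dimethyl-5-(triethylsilyloxy)cyclopent-1-en-1-yl]butanal | O=CC[C@@H](C)C1=C[C@H](O[Si](C)(C)C(C)(C)C)C(C)(C)[C@@H]1O[Si](CC)(CC)CC | intermediate
23 | 5,6-dimethyl-3-methylidene-2H-pyran-2,4(3H)-dione | C=C1C(=O)OC(C)=C(C)C1=O | intermediate
24 | (3R)-3-{(R)-1-[(3S,5R)-3-(tert-butyldimethylsilyloxy)-4,4-dimethyl-5-(triethylsilyloxy)cyclopent-1-en-1-yl]ethyl}-2-hydroxy-7,8-dimethyl-3,4-dihydro-2H,5H-pyrano[4,3-b]pyran-5-one (both C11 anomers) | Cc1oc(=O)c2c(c1C)OC(O)[C@H](C2)[C@@H](C)C3=C[C@H](O[Si](C)(C)C(C)(C)C)C(C)(C)[C@@H]3O[Si](CC)(CC)CC | intermediate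
25 | vinylmagnesium bromide | C=C[Mg]Br | starting material
26 | 3-{(2R,3R)-3-[(3S,5R)-3-(tert-butyldimethylsilyloxy)-4,4-dimethyl-5-(triethylsilyloxy)cyclopent-1-en-1-yl]-2-(1-hydroxyprop-2-en-1-yl)butyl}-4-hydroxy-5,6-dimethyl-2H-pyran-2-one (C11 carbinol epimers) | C=CC(O)[C@H](Cc1c(O)c(C)c(C)oc1=O)[C@@H](C)C2=C[C@H](O[Si](C)(C)C(C)(C)C)C(C)(C)[C@@H]2O[Si](CC)(CC)CC | intermediate
27 | 3-{(2R,3R)-3-[(3S,5R)-3-(tert-butyldimethylsilyloxy)-5-hydroxy-4,4-dimethylcyclopent-1-en-1-yl]-2-(1-hydroxyprop-2-en-1-yl)butyl}-4-hydroxy-5,6-dimethyl-2H-pyran-2-one (C11 carbinol epimers) | C=CC(O)[C@H](Cc1c(O)c(C)c(C)oc1=O)[C@@H](C)C2=C[C@H](O[Si](C)(C)C(C)(C)C)C(C)(C)[C@@H]2O | intermediate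
28 | 3-{(2R,3R)-2-acryloyl-3-[(3S)-3-(tert-butyldimethylsilyloxy)-4,4-dimethyl-5-oxocyclopent-1-en-1-yl]butyl}-4-hydroxy-5,6-dimethyl-2H-pyran-2-one (open form of its C11 hemiketal) | C=CC(=O)[C@H](Cc1c(O)c(C)c(C)oc1=O)[C@@H](C)C2=C[C@H](O[Si](C)(C)C(C)(C)C)C(C)(C)C2=O | intermediate
29 | (2R,3R)-3-{(R)-1-[(3S)-3-(tert-butyldimethylsilyloxy)-4,4-dimethyl-5-oxocyclopent-1-en-1-yl]ethyl}-2-methoxy-7,8-dimethyl-2-vinyl-3,4-dihydro-2H,5H-pyrano[4,3-b]pyran-5-one | Cc1oc(=O)c2c(c1C)O[C@](OC)(C=C)[C@H](C2)[C@@H](C)C3=C[C@H](O[Si](C)(C)C(C)(C)C)C(C)(C)C3=O | intermediate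
30 | ethyl vinyl ether | C=COCC | starting material
31 | 1-ethoxyvinyllithium | [Li]C(=C)OCC | intermediate
32 | dichloro(1-ethoxyvinyl)cerium | C=C(OCC)[Ce](Cl)Cl | intermediate
33 | (2R,3R)-3-{(R)-1-[(3S,5R)-3-(tert-butyldimethylsilyloxy)-5-(1-ethoxyvinyl)-5-hydroxy-4,4-dimethylcyclopent-1-en-1-yl]ethyl}-2-methoxy-7,8-dimethyl-2-vinyl-3,4-dihydro-2H,5H-pyrano[4,3-b]pyran-5-one | Cc1oc(=O)c2c(c1C)O[C@](OC)(C=C)[C@H](C2)[C@@H](C)C3=C[C@H](O[Si](C)(C)C(C)(C)C)C(C)(C)[C@@]3(O)C(=C)OCC | intermediate
34 | (2R,3R)-3-{(R)-1-[(3S,5R)-5-(1-ethoxyvinyl)-3,5-dihydroxy-4,4-dimethylcyclopent-1-en-1-yl]ethyl}-2-methoxy-7,8-dimethyl-2-vinyl-3,4-dihydro-2H,5H-pyrano[4,3-b]pyran-5-one | Cc1oc(=O)c2c(c1C)O[C@](OC)(C=C)[C@H](C2)[C@@H](C)C3=C[C@H](O)C(C)(C)[C@@]3(O)C(=C)OCC | intermediate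
35 | (2R,3R)-3-{(R)-1-[(5R)-5-(1-ethoxyvinyl)-5-hydroxy-4,4-dimethyl-3-oxocyclopent-1-en-1-yl]ethyl}-2-methoxy-7,8-dimethyl-2-vinyl-3,4-dihydro-2H,5H-pyrano[4,3-b]pyran-5-one | Cc1oc(=O)c2c(c1C)O[C@](OC)(C=C)[C@H](C2)[C@@H](C)C3=CC(=O)C(C)(C)[C@@]3(O)C(=C)OCC | intermediate
36 | (2R,3R)-3-{(R)-1-[(5R)-5-(1-ethoxyvinyl)-4,4-dimethyl-3-oxo-5-(trimethylsilyloxy)cyclopent-1-en-1-yl]ethyl}-2-methoxy-7,8-dimethyl-2-vinyl-3,4-dihydro-2H,5H-pyrano[4,3-b]pyran-5-one | Cc1oc(=O)c2c(c1C)O[C@](OC)(C=C)[C@H](C2)[C@@H](C)C3=CC(=O)C(C)(C)[C@@]3(O[Si](C)(C)C)C(=C)OCC | intermediate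
37 | tetracyclic enol ether (rings A–D; C13=C15 with ethoxy on C15; C11 methoxy, C17 trimethylsilyloxy; C11 S, C17 R, C26 R, C28 R) | Cc1oc(=O)c2c(c1C)O[C@]1(OC)C=C(OCC)[C@@]3(O[Si](C)(C)C)C(=CC(=O)C3(C)C)[C@H](C)[C@H]1C2 | intermediate
38 | C13–C15 epoxide of 37 (epoxide oxygen anti to the C11 methoxy and C17 silyloxy groups) | Cc1oc(=O)c2c(c1C)O[C@]1(OC)[C@@H]4O[C@]4(OCC)[C@@]3(O[Si](C)(C)C)C(=CC(=O)C3(C)C)[C@H](C)[C@H]1C2 | intermediate
39 | C15 ketone with C13 carbinol, C11 methoxy and C17 trimethylsilyloxy (C11 S, C13 R, C17 R, C26 R, C28 R) | Cc1oc(=O)c2c(c1C)O[C@]1(OC)[C@H](O)C(=O)[C@@]3(O[Si](C)(C)C)C(=CC(=O)C3(C)C)[C@H](C)[C@H]1C2 | intermediate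
40 | CNP0525404.1 (C11 S, C13 R, C17 R, C26 R, C28 R) | Cc1oc(=O)c2c(c1C)O[C@]1(O)[C@H](O)C(=O)[C@@]3(O)C(=CC(=O)C3(C)C)[C@H](C)[C@H]1C2 | target

Total step count: 22. Longest linear sequence: 18 steps (steps 5–22, from 10).

Steps most likely to fail

Step 21. The catalyst may be taken up by the enol ether as a ruthenium alkoxycarbene that does not turn over, or it may fail to load onto the vinyl group beside the quaternary ketal carbon, so that the diene is recovered or dimerises. The fallback moves the ring closure one step earlier, onto a differently protected substrate: carbinol 35, which has a small free hydroxyl at C17 in place of the silyloxy group, is cyclised in base-washed glassware to the hydroxy enol ether F1. F1 is then silylated as in step 20 and rejoins the route at 37.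

Step 13. The methide released from 6 may be consumed by a second pyranone (methylene-bridged dimer) or by the amine catalyst before the β-branched enamine adds, or the C26 centre may erode facial control at C28. The fallback reverses the polarity, setting out from aldehyde 22. α-Methylenation (aq. CH2O, pyrrolidinium propionate, i-PrOH) gives the 2-substituted acrolein F2. Pyranone 4 then adds through its C3 to the CH2 terminus of F2 under iminium catalysis by the same prolinol silyl ether; protonation of the resulting enamine creates C28 and hemiacetalisation returns to the route at lactol 24. Control at C28 is then by protonation and is less certain, so the C28 epimer may have to be separated.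

Step 17. Addition to the congested C17 ketone may be slow enough for the reagent to open the pyranone instead, or the bulky cerium reagent may lose facial control. The fallback builds the two-carbon unit on 29 in stages with small reagents. Ethynylmagnesium bromide with CeCl3 should give the ethynyl carbinol F3, again anti to the C21 silyloxy group. Copper-catalysed α-selective hydroboration ((SIMes)CuCl, NaOt-Bu, B2pin2, MeOH) gives the 1-borylvinyl carbinol F4. Cu(OAc)2-promoted coupling of the alkenyl boronate with ethanol (Et3N, rt) then gives 33.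

Further compounds
F1 | step 21 | tetracyclic C15 ethyl enol ether with free C17 hydroxyl (des-silyl 37) | Cc1oc(=O)c2c(c1C)O[C@]1(OC)C=C(OCC)[C@@]3(O)C(=CC(=O)C3(C)C)[C@H](C)[C@H]1C2
F2 | step 13 | 2-methylidene derivative of 22: 3-[(3S,5R)-3-(tert-butyldimethylsilyloxy)-4,4-dimethyl-5-(triethylsilyloxy)cyclopent-1-en-1-yl]-2-methylidenebutanal (C26 as in 22) | C=C(C=O)[C@@H](C)C1=C[C@H](O[Si](C)(C)C(C)(C)C)C(C)(C)[C@@H]1O[Si](CC)(CC)CC
F3 | step 17 | C17 ethynyl carbinol (33 with ethynyl in place of 1-ethoxyvinyl) | Cc1oc(=O)c2c(c1C)O[C@](OC)(C=C)[C@H](C2)[C@@H](C)C3=C[C@H](O[Si](C)(C)C(C)(C)C)C(C)(C)[C@@]3(O)C#C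
F4 | step 17 | C17 1-(pinacolboryl)vinyl carbinol (33 with Bpin in place of ethoxy) | Cc1oc(=O)c2c(c1C)O[C@](OC)(C=C)[C@H](C2)[C@@H](C)C3=C[C@H](O[Si](C)(C)C(C)(C)C)C(C)(C)[C@@]3(O)C(=C)B4OC(C)(C)C(C)(C)O4
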